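**Plan**
- Retrosynthetic cuts, in order: the furan O–C2 bond (the ring returns to an open 2-methylalk-3-yne-1,2-diol); the bond between the alkyne and the allylic CH2 of the chain; the benzylic CH2–CH= bond together with the vinylic CH3–C bond; last the carbinol–CH2 bond.
- Enabling feature: the 2-alkyl-4-methylfuran. The ring O comes from the primary hydroxyl, C5–H from the CH2OH carbon, C4–CH3 from the methyl-bearing tertiary carbinol, and C3–H and C2 (carrying the chain CH2) from the two alkyne carbons.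
- Forward: geranyl acetate is oxidised at C8 and then at C1 to an (E)-enal; propargylation creates the carbinol; methylalumination and benzyl cross-coupling append the bis-silylated methylhydroquinone; the C8 bromide is joined to 2-methylbut-3-yne-1,2-diol; the furan, the only ring made, is closed last; fluoride frees the three hydroxyls.
- Stereochemistry: the single (S)-carbinol comes from a chiral phosphoric acid-catalysed allenylboration. Two E-alkenes are inherited from geranyl acetate (SeO2 attacks the E-methyl); the third comes from syn-carboalumination and coupling with retention.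

Key step: step 16

Assumption: diol 23 is used as the racemate, so 24 is a mixture of epimers at the tertiary carbinol, which becomes sp2 in the furan; the facial sense in step 5 is assigned by analogy and is to be checked on 8 by Mosher ester analysis.

**Route**

Step 1
Reactants: 1 geranyl acetate
Product: 2 (2E,6E)-8-hydroxy-3,7-dimethylocta-2,6-dien-1-yl acetate
Conditions: SeO2 (0.1 equiv), t-BuOOH (70% aq, 3 equiv), salicylic acid (0.1 equiv), CH2Cl2, rt
Reagents that add atoms: selenium dioxide O=[Se]=O (catalytic oxygen carrier); tert-butyl hydroperoxide CC(C)(C)OO (terminal oxidant)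
Why: SeO2-catalysed allylic oxidation (ene reaction, then [2,3]-sigmatropic shift) should attack the E-methyl of the electron-richer terminal alkene, the acetate-deactivated 2,3-alkene being left alone, to give the (E)-allylic alcohol.

Step 2
Reactants: 2 (2E,6E)-8-hydroxy-3,7-dimethylocta-2,6-dien-1-yl acetate
Product: 3 (2E,6E)-8-(tert-butyldimethylsilyloxy)-3,7-dimethylocta-2,6-dien-1-yl acetate
Conditions: TBSCl, imidazole, DMF, 0 °C → rt
Reagents that add atoms: tert-butyldimethylsilyl chloride CC(C)(C)[Si](C)(C)Cl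
Why: Imidazole-promoted silylation of a primary allylic alcohol masks the C8 oxygen in a form that should survive methanolysis, oxidation and Me3Al.

Step 3
Reactants: 3 (2E,6E)-8-(tert-butyldimethylsilyloxy)-3,7-dimethylocta-2,6-dien-1-yl acetate
Product: 4 (2E,6E)-8-(tert-butyldimethylsilyloxy)-3,7-dimethylocta-2,6-dien-1-ol
Conditions: K2CO3 (0.2 equiv), MeOH, rt
Reagents that add atoms: none
Why: Base-catalysed transesterification with methanol should remove the acetate while the primary silyl ether stays intact.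

Step 4
Reactants: 4 (2E,6E)-8-(tert-butyldimethylsilyloxy)-3,7-dimethylocta-2,6-dien-1-ol
Product: 5 (2E,6E)-8-(tert-butyldimethylsilyloxy)-3,7-dimethylocta-2,6-dienal
Conditions: (2,2,6,6-tetramethylpiperidin-1-yl)oxyl (TEMPO, 10 mol %), PhI(OAc)2, CH2Cl2, rt
Reagents that add atoms: none
Why: Oxoammonium-mediated (TEMPO/PhI(OAc)2) oxidation of the allylic alcohol should stop at the enal and is known to preserve the geometry of trisubstituted allylic systems.

Step 5
Reactants: 5 (2E,6E)-8-(tert-butyldimethylsilyloxy)-3,7-dimethylocta-2,6-dienal; 6 allenylboronic acid pinacol ester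
Product: 8 (4S,5E,9E)-11-(tert-butyldimethylsilyloxy)-6,10-dimethylundeca-5,9-dien-1-yn-4-ol, via pinacol borate ester 7 (not isolated)
Conditions: 6 (1.5 equiv), (S)-3,3′-bis(2,4,6-triisopropylphenyl)-1,1′-binaphthyl-2,2′-diyl hydrogen phosphate (10 mol %), 4 Å MS, toluene, 0 °C; aq. NaHCO3 work-up
Reagents that add atoms: none
Why: Chiral phosphoric acid-catalysed propargylation (SE2′ allenylboration through a six-membered chair in which the phosphate binds the boronate oxygen and the formyl hydrogen) is expected to deliver the propargyl group to the Si face with the (S)-acid, the mirror image of the Re-face preference of the (R)-acid with aryl and alkenyl aldehydes, and so set the (S)-carbinol under catalyst control.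

Step 6
Reactants: 8 (4S,5E,9E)-11-(tert-butyldimethylsilyloxy)-6,10-dimethylundeca-5,9-dien-1-yn-4-ol
Product: 9 (4S,5E,9E)-4,11-bis(tert-butyldimethylsilyloxy)-6,10-dimethylundeca-5,9-dien-1-yne
Conditions: TBSCl, imidazole, DMF, rt
Reagents that add atoms: tert-butyldimethylsilyl chloride CC(C)(C)[Si](C)(C)Cl
Why: Standard silylation of the secondary alcohol should protect the carbinol for the organoaluminium chemistry without touching the stereocentre.

Step 7
Reactants: 10 2-hydroxy-3-methylbenzaldehyde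
Product: 12 2,5-dihydroxy-3-methylbenzaldehyde, via potassium aryl sulfate 11 (not isolated)
Conditions: K2S2O8, 10% aq. NaOH, 0 °C → rt; then HCl (aq), 80 °C
Reagents that add atoms: potassium peroxodisulfate [K+].[K+].[O-]S(=O)(=O)OOS(=O)(=O)[O-]
Why: In the Elbs persulfate oxidation the phenoxide is attacked by peroxodisulfate at the free para carbon (both ortho positions are blocked by CH3 and CHO), and the aryl sulfate is hydrolysed in hot acid to the hydroquinone.

Step 8
Reactants: 12 2,5-dihydroxy-3-methylbenzaldehyde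
Product: 13 3-methyl-2,5-bis(triisopropylsilyloxy)benzaldehyde
Conditions: TIPSOTf (2.4 equiv), 2,6-lutidine, CH2Cl2, 0 °C → rt
Reagents that add atoms: triisopropylsilyl trifluoromethanesulfonate CC(C)[Si](OS(=O)(=O)C(F)(F)F)(C(C)C)C(C)C
Why: Silyl triflate silylation should cap both phenols, including the hindered hydrogen-bonded one; triisopropylsilyl is chosen because aryl triisopropylsilyl ethers resist borohydride, carbonate and organoaluminium reagents yet fall to fluoride.

Step 9
Reactants: 13 3-methyl-2,5-bis(triisopropylsilyloxy)benzaldehyde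
Product: 14 [3-methyl-2,5-bis(triisopropylsilyloxy)phenyl]methanol
Conditions: NaBH4, THF/MeOH, 0 °C
Reagents that add atoms: none
Why: Borohydride reduction of the aryl aldehyde should be clean, the bulky silyl group disfavouring oxygen-to-oxygen silyl migration to the new benzylic alkoxide.

Step 10
Reactants: 14 [3-methyl-2,5-bis(triisopropylsilyloxy)phenyl]methanol
Product: 16 1-(chloromethyl)-3-methyl-2,5-bis(triisopropylsilyloxy)benzene, via benzylic mesylate 15 (not isolated)
Conditions: MsCl, Et3N, CH2Cl2, −10 °C; then LiCl, THF, rt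
Reagents that add atoms: methanesulfonyl chloride CS(=O)(=O)Cl (atoms kept only in 15); lithium chloride [Li+].[Cl-]
Why: Mesylation followed by SN2 displacement with chloride at the activated benzylic carbon should give the chloride under non-acidic conditions that spare the aryl silyl ethers.

Step 11
Reactants: 9 (4S,5E,9E)-4,11-bis(tert-butyldimethylsilyloxy)-6,10-dimethylundeca-5,9-dien-1-yne; 16 1-(chloromethyl)-3-methyl-2,5-bis(triisopropylsilyloxy)benzene
Product: 18 (2E,6E,8S,10E)-1,8-bis(tert-butyldimethylsilyloxy)-2,6,10-trimethyl-12-[3-methyl-2,5-bis(triisopropylsilyloxy)phenyl]dodeca-2,6,10-triene, via alkenyldimethylalane 17 (not isolated)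
Conditions: Me3Al (2.5 equiv), Cp2ZrCl2 (0.3 equiv), CH2Cl2, 0 °C → rt; excess Me3Al evaporated; then 16, Pd(PPh3)4 (5 mol %, zerovalent palladium), THF, rt
Reagents that add atoms: trimethylaluminium C[Al](C)C
Why: Negishi zirconium-catalysed carboalumination adds methyl and aluminium syn across the terminal alkyne with aluminium on the terminal carbon, and palladium-catalysed cross-coupling of the resulting (E)-alkenylalane with the benzylic chloride proceeds with retention, so the E-trisubstituted alkene should form without touching the stereocentre or the other alkenes.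

Step 12
Reactants: 18 (2E,6E,8S,10E)-1,8-bis(tert-butyldimethylsilyloxy)-2,6,10-trimethyl-12-[3-methyl-2,5-bis(triisopropylsilyloxy)phenyl]dodeca-2,6,10-triene
Product: 19 (2E,6E,8S,10E)-8-(tert-butyldimethylsilyloxy)-2,6,10-trimethyl-12-[3-methyl-2,5-bis(triisopropylsilyloxy)phenyl]dodeca-2,6,10-trien-1-ol
Conditions: (1S)-(+)-10-camphorsulfonic acid (10 mol %), MeOH/CH2Cl2 1:1, 0 °C
Reagents that add atoms: none
Why: Acid-catalysed methanolysis discriminates sterically, so the primary silyl ether should cleave well before the secondary one, and aryl silyl ethers are inert to mild acid.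

Step 13
Reactants: 19 (2E,6E,8S,10E)-8-(tert-butyldimethylsilyloxy)-2,6,10-trimethyl-12-[3-methyl-2,5-bis(triisopropylsilyloxy)phenyl]dodeca-2,6,10-trien-1-ol
Product: 20 (2E,6E,8S,10E)-1-bromo-8-(tert-butyldimethylsilyloxy)-2,6,10-trimethyl-12-[3-methyl-2,5-bis(triisopropylsilyloxy)phenyl]dodeca-2,6,10-triene
Conditions: CBr4, PPh3, CH2Cl2, −20 → 0 °C
Reagents that add atoms: carbon tetrabromide BrC(Br)(Br)Br
Why: The Appel reaction converts the primary allylic alcohol to the bromide by SN2 displacement of the oxyphosphonium under neutral conditions, which should avoid allylic transposition and silyl loss.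

Step 14
Reactants: 21 hydroxyacetone; 22 ethynylmagnesium bromide
Product: 23 2-methylbut-3-yne-1,2-diol (racemic)
Conditions: 22 (2.5 equiv), THF, 0 °C → rt; aq. NH4Cl
Reagents that add atoms: none
Why: Grignard addition to the ketone (the first equivalent deprotonates the hydroxyl) should give the tertiary propargylic diol; its configuration is irrelevant because that carbon becomes aromatic later.

Step 15
Reactants: 20 (2E,6E,8S,10E)-1-bromo-8-(tert-butyldimethylsilyloxy)-2,6,10-trimethyl-12-[3-methyl-2,5-bis(triisopropylsilyloxy)phenyl]dodeca-2,6,10-triene; 23 2-methylbut-3-yne-1,2-diol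
Product: 24 (6E,10E,12S,14E)-12-(tert-butyldimethylsilyloxy)-2,6,10,14-tetramethyl-16-[3-methyl-2,5-bis(triisopropylsilyloxy)phenyl]hexadeca-6,10,14-trien-3-yne-1,2-diol (both C2 epimers)
Conditions: 23 (1.5 equiv), CuI (10 mol %), K2CO3, n-Bu4NBr, DMF, rt, argon
Reagents that add atoms: none
Why: Copper-catalysed, carbonate-mediated coupling of a terminal alkyne with a primary allylic bromide (alkylation of a copper acetylide) should substitute at the unhindered CH2 to give the 1,4-enyne with the E-alkene retained; free hydroxyls are tolerated and the aryl triisopropylsilyl ethers should withstand solid carbonate.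

Step 16
Reactants: 24 (6E,10E,12S,14E)-12-(tert-butyldimethylsilyloxy)-2,6,10,14-tetramethyl-16-[3-methyl-2,5-bis(triisopropylsilyloxy)phenyl]hexadeca-6,10,14-trien-3-yne-1,2-diol (both C2 epimers)
Product: 26 2-[(2E,6E,8S,10E)-8-(tert-butyldimethylsilyloxy)-2,6,10-trimethyl-12-[3-methyl-2,5-bis(triisopropylsilyloxy)phenyl]dodeca-2,6,10-trien-1-yl]-4-methylfuran, via hydroxydihydrofuran 25 (not isolated)
Conditions: Ph3PAuNTf2 (2 mol %, monovalent gold), 4 Å MS, THF, 0 °C → rt
Reagents that add atoms: none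
Why: The cationic gold complex π-activates the C3≡C4 alkyne of 24, the primary hydroxyl adds anti to gold at the distal alkyne carbon to form the O–C2 bond of the furan, protodeauration gives hydroxydihydrofuran 25, and loss of water from its tertiary carbinol aromatises the ring. The closest known reaction type is the gold- or silver-catalysed cyclodehydration of 3-alkyne-1,2-diols to substituted furans. The one ring closes in a 5-endo-dig mode; the tertiary hydroxyl could only close a strained four-membered ring, and the C12 oxygen is silylated and remote. No stereocentre is created, the two epimers at the tertiary carbinol converge because that carbon becomes sp2, and the (S)-silyloxy centre is not involved. The step needs alkyne activation in preference to three trisubstituted alkenes and a fixed substitution pattern: gold is alkynophilic, the nearest alkene stands in a 1,4-relationship that offers no low-strain enyne cyclisation, the adjacent hydroxyl makes the closure fast at low loading, and the methyl on the tertiary carbinol can only become C4–CH3. The nearly neutral conditions should leave the silyl ethers and the acid-sensitive furan intact.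

Step 17
Reactants: 26 2-[(2E,6E,8S,10E)-8-(tert-butyldimethylsilyloxy)-2,6,10-trimethyl-12-[3-methyl-2,5-bis(triisopropylsilyloxy)phenyl]dodeca-2,6,10-trien-1-yl]-4-methylfuran
Product: 27 2-[(2E,5S,6E,10E)-5-hydroxy-3,7,11-trimethyl-12-(4-methylfuran-2-yl)dodeca-2,6,10-trien-1-yl]-6-methylbenzene-1,4-diol (CNP0172089.1)
Conditions: TBAF (4 equiv), AcOH (4 equiv), degassed THF, 0 °C → rt, argon; degassed aq. NH4Cl/Na2S2O4 work-up
Reagents that add atoms: none
Why: Fluoride-mediated desilylation should remove the two aryl triisopropylsilyl ethers rapidly and the secondary silyl ether more slowly, while acetic acid buffering and exclusion of air keep the hydroquinone from oxidising to the quinone and spare the furan.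

**Compound list**
1 | geranyl acetate | CC(C)=CCC/C(C)=C/COC(C)=O | starting material
2 | (2E,6E)-8-hydroxy-3,7-dimethylocta-2,6-dien-1-yl acetate | C/C(=C\COC(C)=O)CC/C=C(\C)CO | intermediate
3 | (2E,6E)-8-(tert-butyldimethylsilyloxy)-3,7-dimethylocta-2,6-dien-1-yl acetate | C/C(=C\COC(C)=O)CC/C=C(\C)CO[Si](C)(C)C(C)(C)C | intermediate
4 | (2E,6E)-8-(tert-butyldimethylsilyloxy)-3,7-dimethylocta-2,6-dien-1-ol | C/C(=C\CO)CC/C=C(\C)CO[Si](C)(C)C(C)(C)C | intermediate
5 | (2E,6E)-8-(tert-butyldimethylsilyloxy)-3,7-dimethylocta-2,6-dienal | C/C(=C\C=O)CC/C=C(\C)CO[Si](C)(C)C(C)(C)C | intermediate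
6 | allenylboronic acid pinacol ester | C=C=CB1OC(C)(C)C(C)(C)O1 | starting material
7 | pinacol borate ester of 8 | C/C(=C\[C@@H](OB1OC(C)(C)C(C)(C)O1)CC#C)CC/C=C(\C)CO[Si](C)(C)C(C)(C)C | intermediate
8 | (4S,5E,9E)-11-(tert-butyldimethylsilyloxy)-6,10-dimethylundeca-5,9-dien-1-yn-4-ol | C/C(=C\[C@@H](O)CC#C)CC/C=C(\C)CO[Si](C)(C)C(C)(C)C | intermediate
9 | (4S,5E,9E)-4,11-bis(tert-butyldimethylsilyloxy)-6,10-dimethylundeca-5,9-dien-1-yne | C/C(=C\[C@@H](O[Si](C)(C)C(C)(C)C)CC#C)CC/C=C(\C)CO[Si](C)(C)C(C)(C)C | intermediate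
10 | 2-hydroxy-3-methylbenzaldehyde | Cc1cccc(C=O)c1O | starting material
11 | potassium 3-formyl-4-hydroxy-5-methylphenyl sulfate | Cc1cc(OS(=O)(=O)[O-])cc(C=O)c1O.[K+] | intermediate
12 | 2,5-dihydroxy-3-methylbenzaldehyde | Cc1cc(O)cc(C=O)c1O | intermediate
13 | 3-methyl-2,5-bis(triisopropylsilyloxy)benzaldehyde | Cc1cc(O[Si](C(C)C)(C(C)C)C(C)C)cc(C=O)c1O[Si](C(C)C)(C(C)C)C(C)C | intermediate
14 | [3-methyl-2,5-bis(triisopropylsilyloxy)phenyl]methanol | Cc1cc(O[Si](C(C)C)(C(C)C)C(C)C)cc(CO)c1O[Si](C(C)C)(C(C)C)C(C)C | intermediate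
15 | 3-methyl-2,5-bis(triisopropylsilyloxy)benzyl methanesulfonate | Cc1cc(O[Si](C(C)C)(C(C)C)C(C)C)cc(COS(C)(=O)=O)c1O[Si](C(C)C)(C(C)C)C(C)C | intermediate
16 | 1-(chloromethyl)-3-methyl-2,5-bis(triisopropylsilyloxy)benzene | Cc1cc(O[Si](C(C)C)(C(C)C)C(C)C)cc(CCl)c1O[Si](C(C)C)(C(C)C)C(C)C | intermediate
17 | [(1E,4S,5E,9E)-4,11-bis(tert-butyldimethylsilyloxy)-2,6,10-trimethylundeca-1,5,9-trien-1-yl]dimethylalane | C/C(=C\[C@@H](O[Si](C)(C)C(C)(C)C)C/C(C)=C/[Al](C)C)CC/C=C(\C)CO[Si](C)(C)C(C)(C)C | intermediate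
18 | (2E,6E,8S,10E)-1,8-bis(tert-butyldimethylsilyloxy)-2,6,10-trimethyl-12-[3-methyl-2,5-bis(triisopropylsilyloxy)phenyl]dodeca-2,6,10-triene | C/C(=C\[C@@H](O[Si](C)(C)C(C)(C)C)C/C(C)=C/Cc1cc(O[Si](C(C)C)(C(C)C)C(C)C)cc(C)c1O[Si](C(C)C)(C(C)C)C(C)C)CC/C=C(\C)CO[Si](C)(C)C(C)(C)C | intermediate
19 | (2E,6E,8S,10E)-8-(tert-butyldimethylsilyloxy)-2,6,10-trimethyl-12-[3-methyl-2,5-bis(triisopropylsilyloxy)phenyl]dodeca-2,6,10-trien-1-ol | C/C(=C\[C@@H](O[Si](C)(C)C(C)(C)C)C/C(C)=C/Cc1cc(O[Si](C(C)C)(C(C)C)C(C)C)cc(C)c1O[Si](C(C)C)(C(C)C)C(C)C)CC/C=C(\C)CO | intermediate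
20 | (2E,6E,8S,10E)-1-bromo-8-(tert-butyldimethylsilyloxy)-2,6,10-trimethyl-12-[3-methyl-2,5-bis(triisopropylsilyloxy)phenyl]dodeca-2,6,10-triene | C/C(=C\[C@@H](O[Si](C)(C)C(C)(C)C)C/C(C)=C/Cc1cc(O[Si](C(C)C)(C(C)C)C(C)C)cc(C)c1O[Si](C(C)C)(C(C)C)C(C)C)CC/C=C(\C)CBr | intermediate
21 | hydroxyacetone | CC(=O)CO | starting material
22 | ethynylmagnesium bromide | C#C[Mg]Br | starting material
23 | 2-methylbut-3-yne-1,2-diol (racemic) | C#CC(C)(O)CO | intermediate
24 | (6E,10E,12S,14E)-12-(tert-butyldimethylsilyloxy)-2,6,10,14-tetramethyl-16-[3-methyl-2,5-bis(triisopropylsilyloxy)phenyl]hexadeca-6,10,14-trien-3-yne-1,2-diol (both C2 epimers) | C/C(=C\[C@@H](O[Si](C)(C)C(C)(C)C)C/C(C)=C/Cc1cc(O[Si](C(C)C)(C(C)C)C(C)C)cc(C)c1O[Si](C(C)C)(C(C)C)C(C)C)CC/C=C(\C)CC#CC(C)(O)CO | intermediate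
25 | 5-[(2E,6E,8S,10E)-8-(tert-butyldimethylsilyloxy)-2,6,10-trimethyl-12-[3-methyl-2,5-bis(triisopropylsilyloxy)phenyl]dodeca-2,6,10-trien-1-yl]-3-methyl-2,3-dihydrofuran-3-ol (both C3 epimers) | C/C(=C\[C@@H](O[Si](C)(C)C(C)(C)C)C/C(C)=C/Cc1cc(O[Si](C(C)C)(C(C)C)C(C)C)cc(C)c1O[Si](C(C)C)(C(C)C)C(C)C)CC/C=C(\C)CC1=CC(C)(O)CO1 | intermediate
26 | 2-[(2E,6E,8S,10E)-8-(tert-butyldimethylsilyloxy)-2,6,10-trimethyl-12-[3-methyl-2,5-bis(triisopropylsilyloxy)phenyl]dodeca-2,6,10-trien-1-yl]-4-methylfuran | C/C(=C\[C@@H](O[Si](C)(C)C(C)(C)C)C/C(C)=C/Cc1cc(O[Si](C(C)C)(C(C)C)C(C)C)cc(C)c1O[Si](C(C)C)(C(C)C)C(C)C)CC/C=C(\C)Cc1cc(C)co1 | intermediate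
27 | 2-[(2E,5S,6E,10E)-5-hydroxy-3,7,11-trimethyl-12-(4-methylfuran-2-yl)dodeca-2,6,10-trien-1-yl]-6-methylbenzene-1,4-diol (CNP0172089.1) | C/C(=C\[C@@H](O)C/C(C)=C/Cc1cc(O)cc(C)c1O)CC/C=C(\C)Cc1cc(C)co1 | target

**Count and risks**
Total steps: 17. Longest linear sequence: 12 (steps 1–6, 11–13, 15–17, from geranyl acetate).

Step 11 is the most exposed. Methylalumination may stall or lose regiocontrol; residual Me3Al may ionise the electron-rich benzylic chloride (Friedel–Crafts-type consumption or methyl transfer); oxidative addition and transmetalation next to the bulky ortho silyloxy group may be slow. The fallback sets out from 9 and 16 and returns at 18. Alkenylalane 17 is quenched with I2 to give (1E,4S,5E,9E)-4,11-bis(tert-butyldimethylsilyloxy)-1-iodo-2,6,10-trimethylundeca-1,5,9-triene F1, which is purified. Chloride 16 is converted with Zn dust and LiCl in THF into [3-methyl-2,5-bis(triisopropylsilyloxy)benzyl]zinc chloride F2. Negishi coupling of F1 with F2 (Pd(PPh3)4, THF, rt to 50 °C) should then give 18 with the polarity of the partners reversed and no aluminium Lewis acid present.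

Step 15 comes next. The allylcopper pathway may give allylic transposition or erode the alkene geometry, the unprotected diol may be O-allylated, or turnover may be slow. The fallback sets out from 20 and returns at 24, building the diol in stages. Bromide 20 is coupled with ethynylmagnesium bromide 22 (CuBr·SMe2 catalytic, THF) to give (4E,8E,10S,12E)-10-(tert-butyldimethylsilyloxy)-4,8,12-trimethyl-14-[3-methyl-2,5-bis(triisopropylsilyloxy)phenyl]tetradeca-4,8,12-trien-1-yne F3. Hydroxyacetone 21 is silylated (Et3SiCl, imidazole) to 1-(triethylsilyloxy)propan-2-one F4. The lithium acetylide of F3 (n-BuLi, THF, −78 °C) is added to F4 to give (6E,10E,12S,14E)-12-(tert-butyldimethylsilyloxy)-2,6,10,14-tetramethyl-16-[3-methyl-2,5-bis(triisopropylsilyloxy)phenyl]-1-(triethylsilyloxy)hexadeca-6,10,14-trien-3-yn-2-ol F5. Pyridinium p-toluenesulfonate in MeOH at 0 °C then removes the primary triethylsilyl group to give 24.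

Step 5 is third. Facial discrimination may be insufficient with a β,β-disubstituted enal, or the uncatalysed allenylboration may compete and lower the enantiomeric purity. The fallback sets out from 5 and returns at 9, replacing catalyst control by a separable auxiliary-controlled aldol. A Nagao-type acetate aldol of 5 with the titanium enolate of N-acetyl-(4R)-4-isopropyl-1,3-thiazolidine-2-thione (TiCl4, i-Pr2NEt, CH2Cl2, −78 °C) should give (3S,4E,8E)-10-(tert-butyldimethylsilyloxy)-3-hydroxy-1-[(4R)-4-isopropyl-2-thioxo-1,3-thiazolidin-3-yl]-5,9-dimethyldeca-4,8-dien-1-one F6. The auxiliary enantiomer is chosen on the chelated chair model, and the minor diastereomer is removed by chromatography. Silylation (TBSOTf, 2,6-lutidine) gives its 3-O-tert-butyldimethylsilyl ether F7. DIBAL-H at −78 °C cleaves the thioimide directly to (3S,4E,8E)-3,10-bis(tert-butyldimethylsilyloxy)-5,9-dimethyldeca-4,8-dienal F8. Ohira–Bestmann homologation (dimethyl (1-diazo-2-oxopropyl)phosphonate, K2CO3, MeOH) then gives 9.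

Further compounds
F1 | step 11 | (1E,4S,5E,9E)-4,11-bis(tert-butyldimethylsilyloxy)-1-iodo-2,6,10-trimethylundeca-1,5,9-triene | C/C(=C\[C@@H](O[Si](C)(C)C(C)(C)C)C/C(C)=C/I)CC/C=C(\C)CO[Si](C)(C)C(C)(C)C
F2 | step 11 | [3-methyl-2,5-bis(triisopropylsilyloxy)benzyl]zinc chloride | Cc1cc(O[Si](C(C)C)(C(C)C)C(C)C)cc(C[Zn]Cl)c1O[Si](C(C)C)(C(C)C)C(C)C
F3 | step 15 | (4E,8E,10S,12E)-10-(tert-butyldimethylsilyloxy)-4,8,12-trimethyl-14-[3-methyl-2,5-bis(triisopropylsilyloxy)phenyl]tetradeca-4,8,12-trien-1-yne | C/C(=C\[C@@H](O[Si](C)(C)C(C)(C)C)C/C(C)=C/Cc1cc(O[Si](C(C)C)(C(C)C)C(C)C)cc(C)c1O[Si](C(C)C)(C(C)C)C(C)C)CC/C=C(\C)CC#C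
F4 | step 15 | 1-(triethylsilyloxy)propan-2-one | CC(=O)CO[Si](CC)(CC)CC
F5 | step 15 | (6E,10E,12S,14E)-12-(tert-butyldimethylsilyloxy)-2,6,10,14-tetramethyl-16-[3-methyl-2,5-bis(triisopropylsilyloxy)phenyl]-1-(triethylsilyloxy)hexadeca-6,10,14-trien-3-yn-2-ol | C/C(=C\[C@@H](O[Si](C)(C)C(C)(C)C)C/C(C)=C/Cc1cc(O[Si](C(C)C)(C(C)C)C(C)C)cc(C)c1O[Si](C(C)C)(C(C)C)C(C)C)CC/C=C(\C)CC#CC(C)(O)CO[Si](CC)(CC)CC
F6 | step 5 | (3S,4E,8E)-10-(tert-butyldimethylsilyloxy)-3-hydroxy-1-[(4R)-4-isopropyl-2-thioxo-1,3-thiazolidin-3-yl]-5,9-dimethyldeca-4,8-dien-1-one | C/C(=C\[C@@H](O)CC(=O)N1C(=S)SC[C@H]1C(C)C)CC/C=C(\C)CO[Si](C)(C)C(C)(C)C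
F7 | step 5 | (3S,4E,8E)-3,10-bis(tert-butyldimethylsilyloxy)-1-[(4R)-4-isopropyl-2-thioxo-1,3-thiazolidin-3-yl]-5,9-dimethyldeca-4,8-dien-1-one | C/C(=C\[C@@H](O[Si](C)(C)C(C)(C)C)CC(=O)N1C(=S)SC[C@H]1C(C)C)CC/C=C(\C)CO[Si](C)(C)C(C)(C)C
F8 | step 5 | (3S,4E,8E)-3,10-bis(tert-butyldimethylsilyloxy)-5,9-dimethyldeca-4,8-dienal | C/C(=C\[C@@H](O[Si](C)(C)C(C)(C)C)CC=O)CC/C=C(\C)CO[Si](C)(C)C(C)(C)C
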